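## Analysis of the target

- The target 18 is a flavone, 2-(2,5-dihydroxy-3,4-dimethoxyphenyl)-5-hydroxy-7-methoxy-4H-chromen-4-one. Ring A (C4a–C8a) carries OH at C5 and OMe at C7. Ring C holds O1, C2, an unsubstituted C3 and the C4 carbonyl. Ring B sits on C2 and is oxygenated at four carbons (2'-OH, 3'-OMe, 4'-OMe, 5'-OH), with hydrogen only at C6'.
- There is no stereocentre, so every difficulty is one of regiochemistry and oxidation level: six ring oxygens, three methylated and three free, each at one defined carbon.
- Ring B is a 2,3-dimethoxyhydroquinone. Once its two para hydroxyls are free it oxidises easily to the quinone, so they should stay masked until the last step.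
- Ring A is a phloroglucinol-type ring, strongly nucleophilic at C6 and C8, and therefore intolerant of electrophilic halogen sources.
- Ring B has its own ortho hydroxyl (2'-OH). An open-chain 1,3-diketone between two ortho-hydroxyaryl groups could close a pyranone onto either ring, so ring C closure must be directed to ring A.
- The strategy rests on the chain C4–C3–C2. It is a three-carbon unit oxygenated at both ends, joining ring A (at C4) to ring B (at C2), which is the oxidation pattern of a β-diketone. A 3,5-diarylisoxazole with ring A on the C=N carbon and ring B on the C–O carbon carries that unit in latent form, and it can be made by forming C3–C4 and the C2–O bond in a single cycloaddition.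
- A supporting feature: with O1–C2 opened, ring A is a 4-methoxy-2,6-dioxygenated phenyl group, symmetric about the C4a–C7 axis. Its two ortho substituents can stabilise a nitrile oxide, and either ortho oxygen closes ring C to the same flavone.

## Retrosynthetic reasoning

**18 from 17.** The two benzyl C–O bonds on ring B are cut last. The hydroquinone stays protected through every earlier step, and the final hydrogenolysis only has to spare the chromone C2–C3 bond and the methyl ethers.

**17 from 15 (through 16).** Ring C is opened at O1–C2, giving the diketone 16, and 16 is traced back to the enaminone 15, in which C4 carries nitrogen and the ring A phenols are MOM ethers. Cutting O1–C2 rather than C4–C4a keeps ring A intact and turns ring C formation into a cyclodehydration. In the forward direction acid has to remove the MOM groups, hydrolyse the vinylogous amide and close the ring. The benzyl ethers on ring B survive, so only ring A offers a nucleophilic phenol.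

**15 from 14.** The nitrogen on C4 is reconnected to the oxygen on C2, which gives the isoxazole 14. The gain is that the chelating, enolisable diketone is carried as a stable aromatic heterocycle through the fragment union. The forward step is a reductive N–O cleavage that must leave benzyl ethers untouched.

**14 from 13 and 7.** The isoxazole is cut at C3–C4 and C2–O (flavone numbering), the two bonds a 1,3-dipolar cycloaddition forms. This divides the molecule into its two arenes: nitrile oxide 13 with one extra carbon on ring A, and alkyne 7 with two extra carbons on ring B. The forward reaction must deliver the 3,5-diaryl regiochemistry, because the 3,4-isomer would put ring B on C3.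

**13 from 12, 11, 9 and 8.** The dipole comes from oxime 12 by dehydrogenation, and 12 from aldehyde 11. The bond between ring A and the future C4 is made by directed metalation and formylation of bis-MOM ether 9, at the carbon between its two MOM ethers. Ether 9 comes from the diol 8.

**7 from 6, 4, 3, 2 and 1.** The alkyne is the one-carbon homologue of aldehyde 6. Aldehyde 6 comes from formylation of the C2-symmetric tetraether 4, which has only one kind of ring C–H. Ether 4 comes from phenol 1 by para-oxidation to quinone 2, reduction to hydroquinone 3 and benzylation.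

## Alternatives that were turned down

**Alternative 1: ring B by squarate ring expansion.**
- Disconnection: ring B is taken apart into a four-carbon squarate unit (C2'–C5' with all four oxygens) and a two-carbon alkene unit (C1' and C6').
- Forward key step: the adduct of an acetal-bearing alkenyllithium with a dialkyl squarate is 4-(3,3-diethoxyprop-1-en-2-yl)-4-hydroxy-2,3-dimethoxycyclobut-2-en-1-one A1. On heating, A1 should open to a dienylketene, close the C5'–C6' bond by 6π electrocyclisation and tautomerise to 2-(diethoxymethyl)-5,6-dimethoxybenzene-1,4-diol A2.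
- For: every ring B oxygen and the carbon substituent are placed by construction, and the key step needs no reagent.
- Against: it solves a problem that is already easy. The same pattern is reached from phenol 1 through the symmetric ether 4, where formylation has no regiochemical choice. A2 is a free, oxidisable hydroquinone with an acid-labile acetal. It still needs benzylation and unmasking to reach the stage of 6, which is four operations, no fewer than steps 1–4.
- Comparison: on ring B regiocontrol the two are equal. The alternative leaves the linking of the rings and the direction of ring C closure untouched, whereas the chosen strategy spends its key step on exactly that.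

**Alternative 2: biomimetic Claisen folding of a pyrone-masked polyketide.**
- Disconnection: ring A is cut at C4a–C8a, back to 1-[2,5-bis(benzyloxy)-3,4-dimethoxyphenyl]-4-(4-methoxy-2-oxo-2H-pyran-6-yl)butane-1,3-dione A3.
- Forward key step: methanolic methoxide should open the pyrone of A3 to a methyl ester, and the C4a methylene should attack that ester carbon. This closes ring A and gives 1-[2,5-bis(benzyloxy)-3,4-dimethoxyphenyl]-3-(2,6-dihydroxy-4-methoxyphenyl)propane-1,3-dione A4, which is the same diketone as intermediate 16.
- For: ring A and the diketone arise in one operation. The C7 methoxy group is fixed by the pyrone, so no directed metalation is needed. The nitrogen detour of steps 8, 9 and 11 is avoided. On these points it is stronger than the chosen route.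
- Against: A3 is a tricarbonyl chain that must be built by Claisen-type acylations with a hindered ring B acyl donor, and it exists as several enol forms. Once the pyrone is opened, aldol closure onto a ketone, O-cyclisation to a 4-pyranone and relactonisation all compete with the wanted C-acylation.
- Comparison: the endgame from A4 is the same as steps 12 and 13. The chosen strategy offers in exchange a key step with essentially one reaction channel between two stable arenes, and it reveals the diketone only when it is to cyclise.

**Alternative 3: silyloxyfuran Diels–Alder on an ethynylchromone.**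
- Disconnection: ring B is cut at C1'–C2' and C5'–C6', back to 5-(benzyloxy)-2-ethynyl-7-methoxy-4H-chromen-4-one A5 and tert-butyl[(3,4-dimethoxyfuran-2-yl)oxy]dimethylsilane A6.
- Forward key step: cycloaddition of A6 across the alkyne of A5 and opening of the oxygen bridge should give 5-(benzyloxy)-2-{2-[(tert-butyldimethylsilyl)oxy]-5-hydroxy-3,4-dimethoxyphenyl}-7-methoxy-4H-chromen-4-one A7.
- For: the chromone is finished before the union. Polarisation matches, since the nucleophilic furan C5 meets the electrophilic terminal alkyne carbon. The two ring B oxygens emerge differentiated, and the union is very late.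
- Against: A6 is a hydrolytically labile diene that must be made from a tetronic-acid-type butenolide. A5 takes several steps and is a Michael acceptor at both C2 and the alkyne terminus. Stepwise vinylogous Michael addition, stopping at a butenolide, is therefore a likely diversion from cycloaddition and aromatisation. Two deprotections still follow.
- Comparison: it is stronger in convergence at the last stage, but the differentiation of the 2'- and 5'-oxygens is not needed for 18. The chosen route uses cheap arenes and a cycloaddition whose regiochemistry is secured by the terminal alkyne.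

Key step: step 10

Assumption: in step 12 the enaminone is taken to hydrolyse to the diketone 16 before ring closure; if closure came first, the nitrogen would be lost after cyclisation instead, with the same product 17.

## Route

Step 1
Reactants: 1 2,3-dimethoxyphenol
Product: 2 2,3-dimethoxy-1,4-benzoquinone
Conditions: K2[ON(SO3)2] (2.2 equiv), KH2PO4, H2O/MeOH, 0 °C to rt
Reagents that add atoms: potassium nitrosodisulfonate K2[ON(SO3)2], [K+].[K+].[O]N(S(=O)(=O)[O-])S(=O)(=O)[O-]
Why: Teuber oxidation: the nitroxide abstracts the phenolic hydrogen, a second equivalent couples at the free para carbon, and loss of imidodisulfonate gives the para-quinone.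

Step 2
Reactants: 2 2,3-dimethoxy-1,4-benzoquinone
Product: 3 2,3-dimethoxybenzene-1,4-diol
Conditions: Na2S2O4, EtOAc/H2O, rt, under N2
Reagents that add atoms: none
Why: Dithionite reduction of a quinone to its hydroquinone is fast and clean; the air-sensitive diol is carried on at once.

Step 3
Reactants: 3 2,3-dimethoxybenzene-1,4-diol
Product: 4 1,4-bis(benzyloxy)-2,3-dimethoxybenzene
Conditions: BnBr, K2CO3, DMF, rt, under N2
Reagents that add atoms: benzyl bromide, BrCc1ccccc1
Why: Williamson etherification of both phenoxides; benzyl ethers are chosen because they survive base, the Vilsmeier reagent, Mo(CO)6 and aqueous HCl, and fall only to the final hydrogenolysis.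

Step 4
Reactants: 4 1,4-bis(benzyloxy)-2,3-dimethoxybenzene
Product: 6 2,5-bis(benzyloxy)-3,4-dimethoxybenzaldehyde, via benzylidene iminium chloride 5 (not isolated)
Conditions: POCl3, DMF, 70 °C; then aq. NaOAc
Reagents that add atoms: N,N-dimethylformamide, CN(C)C=O; water, O
Why: Vilsmeier–Haack formylation of a tetraalkoxybenzene; 4 is C2-symmetric with a single kind of ring C–H (ortho to a benzyloxy and para to a methoxy group), so only one aldehyde can form.

Step 5
Reactants: 6 2,5-bis(benzyloxy)-3,4-dimethoxybenzaldehyde
Product: 7 1,4-bis(benzyloxy)-5-ethynyl-2,3-dimethoxybenzene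
Conditions: dimethyl (1-diazo-2-oxopropyl)phosphonate, K2CO3, MeOH, rt
Reagents that add atoms: dimethyl (1-diazo-2-oxopropyl)phosphonate, CC(=O)C(=[N+]=[N-])P(=O)(OC)OC
Why: Ohira–Bestmann variant of the Seyferth–Gilbert homologation: methanolysis frees the diazomethylphosphonate anion, which olefinates the non-enolisable aldehyde; loss of N2 and a 1,2-hydrogen shift give the terminal alkyne.

Step 6
Reactants: 8 5-methoxyresorcinol (5-methoxybenzene-1,3-diol)
Product: 9 1-methoxy-3,5-bis(methoxymethoxy)benzene
Conditions: MOMCl, i-Pr2NEt, CH2Cl2, 0 °C to rt
Reagents that add atoms: chloromethyl methyl ether, COCCl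
Why: Standard MOM protection; MOM is chosen for its directing power in step 7, its bulk beside the later nitrile oxide, and its removal by acid in step 12 while benzyl ethers stay.

Step 7
Reactants: 9 1-methoxy-3,5-bis(methoxymethoxy)benzene
Product: 11 4-methoxy-2,6-bis(methoxymethoxy)benzaldehyde, via aryllithium 10 (not isolated)
Conditions: n-BuLi, TMEDA, THF, 0 °C; DMF, 0 °C to rt; H2O
Reagents that add atoms: N,N-dimethylformamide, CN(C)C=O
Why: Directed ortho-metalation: the carbon between the two MOM ethers is doubly coordinated and doubly acidified, and MOM outranks OMe as a directing group, so lithiation should occur there before formylation. A minor isomer from metalation next to OMe would be unsymmetrical and separable here.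

Step 8
Reactants: 11 4-methoxy-2,6-bis(methoxymethoxy)benzaldehyde
Product: 12 (E)-4-methoxy-2,6-bis(methoxymethoxy)benzaldehyde oxime
Conditions: NH2OH·HCl, NaOAc, EtOH/H2O, rt
Reagents that add atoms: hydroxylamine hydrochloride, Cl.NO
Why: Oxime condensation under acetate buffer, mild enough for the MOM ethers; the E aldoxime is expected, and its geometry does not matter for step 9.

Step 9
Reactants: 12 (E)-4-methoxy-2,6-bis(methoxymethoxy)benzaldehyde oxime
Product: 13 4-methoxy-2,6-bis(methoxymethoxy)benzonitrile oxide
Conditions: PhI(OAc)2, MeOH, 0 °C; then aq. NaHCO3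
Reagents that add atoms: none
Why: Oxidative dehydrogenation of an aldoxime by PhI(OAc)2 (ligand exchange at iodine, then loss of PhI and AcOH). A halogen-free oxidant is used because N-chlorosuccinimide or hypochlorite would chlorinate the phloroglucinol-type ring. The two ortho MOM ethers should make the dipole isolable, as for other 2,6-disubstituted benzonitrile oxides.

Step 10
Reactants: 13 4-methoxy-2,6-bis(methoxymethoxy)benzonitrile oxide; 7 1,4-bis(benzyloxy)-5-ethynyl-2,3-dimethoxybenzene
Product: 14 5-[2,5-bis(benzyloxy)-3,4-dimethoxyphenyl]-3-[4-methoxy-2,6-bis(methoxymethoxy)phenyl]isoxazole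
Conditions: toluene, 80 °C (13 in slight excess)
Reagents that add atoms: none
Why: Huisgen 1,3-dipolar cycloaddition: the nitrile oxide adds across the alkyne in one concerted, asynchronous step, its carbon bonding to the terminal alkyne carbon (C4–C3 of the flavone) and its oxygen to the internal carbon (the C2–O bond). The closest known reaction is the thermal addition of stable di-ortho-substituted benzonitrile oxides to arylacetylenes, which gives 3,5-diarylisoxazoles. The isoxazole ring closes by intermolecular (3+2) cycloaddition, suprafacial on both partners, with both σ bonds formed in the same step, and no stereocentre is created. The step needs 3,5- over 3,4-regiochemistry; the terminal alkyne secures it, since its unhindered CH carbon, which also has the larger frontier orbital coefficient, meets the hindered dipole carbon. The two ortho MOM-oxy groups shield the CNO carbon and so hold back dimerisation to the furoxan. The temperature is kept at 80 °C so that thermal isomerisation of the dipole stays slow. No base, oxidant or acid is present, so MOM and benzyl ethers are untouched.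

Step 11
Reactants: 14 5-[2,5-bis(benzyloxy)-3,4-dimethoxyphenyl]-3-[4-methoxy-2,6-bis(methoxymethoxy)phenyl]isoxazole
Product: 15 (Z)-3-amino-1-[2,5-bis(benzyloxy)-3,4-dimethoxyphenyl]-3-[4-methoxy-2,6-bis(methoxymethoxy)phenyl]prop-2-en-1-one
Conditions: Mo(CO)6, MeCN/H2O, 80 °C
Reagents that add atoms: none
Why: Reductive N–O cleavage of an isoxazole by Mo(CO)6 in wet acetonitrile: coordination at nitrogen, N–O scission and hydrolysis of the metal–nitrogen species give the hydrogen-bonded Z β-enaminoketone. Unlike hydrogenolysis it leaves the benzyl ethers, and the neutral medium leaves the MOM ethers.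

Step 12
Reactants: 15 (Z)-3-amino-1-[2,5-bis(benzyloxy)-3,4-dimethoxyphenyl]-3-[4-methoxy-2,6-bis(methoxymethoxy)phenyl]prop-2-en-1-one
Product: 17 2-[2,5-bis(benzyloxy)-3,4-dimethoxyphenyl]-5-hydroxy-7-methoxy-4H-chromen-4-one, via 1,3-diketone 16 (not isolated)
Conditions: 3 M aq. HCl, MeOH/THF, 60 °C
Reagents that add atoms: water, O
Why: Acid removes both MOM ethers and hydrolyses the vinylogous amide to diketone 16; a ring A phenol then adds to the C2 carbonyl (6-exo-trig) and dehydration closes ring C, the classical cyclodehydration of o-hydroxyaryl β-diketones to flavones. Ring A is symmetric, so either phenol gives the same product, and ring B cannot compete because its phenols are still benzylated.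

Step 13
Reactants: 17 2-[2,5-bis(benzyloxy)-3,4-dimethoxyphenyl]-5-hydroxy-7-methoxy-4H-chromen-4-one
Product: 18 2-(2,5-dihydroxy-3,4-dimethoxyphenyl)-5-hydroxy-7-methoxy-4H-chromen-4-one
Conditions: H2 (1 atm), Pd/C, EtOAc/MeOH, rt; work-up under N2
Reagents that add atoms: none
Why: Hydrogenolysis of the two aryl benzyl ethers over Pd/C; the chromone C2–C3 bond is a vinylogous ester that should resist hydrogenation at 1 atm, and inert work-up protects the freed hydroquinone.

## Compound list

1 | 2,3-dimethoxyphenol | COc1cccc(O)c1OC | starting material
2 | 2,3-dimethoxy-1,4-benzoquinone | COC1=C(OC)C(=O)C=CC1=O | intermediate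
3 | 2,3-dimethoxybenzene-1,4-diol | COc1c(O)ccc(O)c1OC | intermediate
4 | 1,4-bis(benzyloxy)-2,3-dimethoxybenzene | COc1c(OCc2ccccc2)ccc(OCc2ccccc2)c1OC | intermediate
5 | {[2,5-bis(benzyloxy)-3,4-dimethoxyphenyl]methylidene}dimethyliminium chloride (not isolated) | C[N+](C)=Cc1cc(OCc2ccccc2)c(OC)c(OC)c1OCc1ccccc1.[Cl-] | intermediate
6 | 2,5-bis(benzyloxy)-3,4-dimethoxybenzaldehyde | O=Cc1cc(OCc2ccccc2)c(OC)c(OC)c1OCc1ccccc1 | intermediate
7 | 1,4-bis(benzyloxy)-5-ethynyl-2,3-dimethoxybenzene | C#Cc1cc(OCc2ccccc2)c(OC)c(OC)c1OCc1ccccc1 | intermediate
8 | 5-methoxyresorcinol (5-methoxybenzene-1,3-diol) | COc1cc(O)cc(O)c1 | starting material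
9 | 1-methoxy-3,5-bis(methoxymethoxy)benzene | COCOc1cc(OC)cc(OCOC)c1 | intermediate
10 | [4-methoxy-2,6-bis(methoxymethoxy)phenyl]lithium (not isolated) | [Li]c1c(OCOC)cc(OC)cc1OCOC | intermediate
11 | 4-methoxy-2,6-bis(methoxymethoxy)benzaldehyde | COCOc1cc(OC)cc(OCOC)c1C=O | intermediate
12 | (E)-4-methoxy-2,6-bis(methoxymethoxy)benzaldehyde oxime | COCOc1cc(OC)cc(OCOC)c1/C=N/O | intermediate
13 | 4-methoxy-2,6-bis(methoxymethoxy)benzonitrile oxide | COCOc1cc(OC)cc(OCOC)c1C#[N+][O-] | intermediate
14 | 5-[2,5-bis(benzyloxy)-3,4-dimethoxyphenyl]-3-[4-methoxy-2,6-bis(methoxymethoxy)phenyl]isoxazole | COCOc1cc(OC)cc(OCOC)c1-c1cc(-c2cc(OCc3ccccc3)c(OC)c(OC)c2OCc2ccccc2)on1 | intermediate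
15 | (Z)-3-amino-1-[2,5-bis(benzyloxy)-3,4-dimethoxyphenyl]-3-[4-methoxy-2,6-bis(methoxymethoxy)phenyl]prop-2-en-1-one | COCOc1cc(OC)cc(OCOC)c1/C(N)=C/C(=O)c1cc(OCc2ccccc2)c(OC)c(OC)c1OCc1ccccc1 | intermediate
16 | 1-[2,5-bis(benzyloxy)-3,4-dimethoxyphenyl]-3-(2,6-dihydroxy-4-methoxyphenyl)propane-1,3-dione (not isolated) | COc1cc(O)c(C(=O)CC(=O)c2cc(OCc3ccccc3)c(OC)c(OC)c2OCc2ccccc2)c(O)c1 | intermediate
17 | 2-[2,5-bis(benzyloxy)-3,4-dimethoxyphenyl]-5-hydroxy-7-methoxy-4H-chromen-4-one | COc1cc(O)c2c(=O)cc(-c3cc(OCc4ccccc4)c(OC)c(OC)c3OCc3ccccc3)oc2c1 | intermediate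
18 | 2-(2,5-dihydroxy-3,4-dimethoxyphenyl)-5-hydroxy-7-methoxy-4H-chromen-4-one | COc1cc(O)c2c(=O)cc(-c3cc(O)c(OC)c(OC)c3O)oc2c1 | target

## Step count and risks

Total step count: 13. Longest linear sequence: 9 steps (steps 1–5, then 10–13); the ring A branch (steps 6–9) joins at step 10.

**Step 10 (key step).** Both partners are electron-rich and the dipole is flanked by two ortho substituents. The cycloaddition may therefore be slow enough that thermal isomerisation or slow dimerisation of the dipole outruns it at the temperature required. Leakage to the 3,4-regiochemistry is the lesser concern.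

Fallback: the dipolarophile is changed to an alkene and the heterocycle is dehydrogenated afterwards. The fallback sets out from aldehyde 6 and uses dipole 13. Wittig methylenation of 6 (Ph3P=CH2, THF) should give 1,4-bis(benzyloxy)-5-ethenyl-2,3-dimethoxybenzene F1. Terminal alkenes add nitrile oxides faster than alkynes, so F1 and 13 should combine at lower temperature, again with the oxygen on the substituted carbon. The product would be racemic 5-[2,5-bis(benzyloxy)-3,4-dimethoxyphenyl]-3-[4-methoxy-2,6-bis(methoxymethoxy)phenyl]-4,5-dihydroisoxazole F2. Dehydrogenation of F2 with DDQ in warm toluene removes its one stereocentre and returns to the route at 14.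

**Step 9.** The oxidant may attack the very electron-rich ring, or the acetic acid and methanol present may add to the dipole or loosen a MOM ether before the dipole is isolated.

Fallback: the three-carbon link is built without any dipole. The fallback sets out from alkyne 7 and aldehyde 11. Deprotonation of 7 with n-BuLi (THF, −78 °C) and addition to 11 should give racemic 3-[2,5-bis(benzyloxy)-3,4-dimethoxyphenyl]-1-[4-methoxy-2,6-bis(methoxymethoxy)phenyl]prop-2-yn-1-ol F3. Oxidation with MnO2 gives 3-[2,5-bis(benzyloxy)-3,4-dimethoxyphenyl]-1-[4-methoxy-2,6-bis(methoxymethoxy)phenyl]prop-2-yn-1-one F4. Conjugate addition of diethylamine (EtOH, rt) gives (E)-3-[2,5-bis(benzyloxy)-3,4-dimethoxyphenyl]-3-(diethylamino)-1-[4-methoxy-2,6-bis(methoxymethoxy)phenyl]prop-2-en-1-one F5. The amine adduct is used so that closure is six-membered and not five-membered. Aqueous HCl in MeOH at 60 °C then removes the MOM groups, and a ring A phenol displaces the amine by addition–elimination. This returns to the route at 17.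

**Step 4.** The methoxy group para to the reacting carbon is twisted out of conjugation by its two neighbours, so electrophilic attack by the weak Vilsmeier electrophile may stall. Prolonged heating with the HCl formed may start to cleave a benzyl ether.

Fallback: the carbon is introduced through a halogen. The fallback sets out from 4. Bromination with N-bromosuccinimide (MeCN, 0 °C), a far easier substitution at the same unique position, should give 1,4-bis(benzyloxy)-5-bromo-2,3-dimethoxybenzene F6. Bromine–lithium exchange (n-BuLi, THF, −78 °C) and quenching with DMF return to the route at 6.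

**Step 13.** Over-reduction of the C2–C3 bond may accompany the second debenzylation, and the freed hydroquinone may oxidise in air during isolation.

Fallback: non-reductive debenzylation. From 17, BCl3 with pentamethylbenzene as cation scavenger (CH2Cl2, −78 °C) should cleave both benzyl ethers while sparing the methyl ethers. It leads directly to 18 and makes no new compound (entry F0).

## Further compounds

F1 | step 10 | 1,4-bis(benzyloxy)-5-ethenyl-2,3-dimethoxybenzene | C=Cc1cc(OCc2ccccc2)c(OC)c(OC)c1OCc1ccccc1
F2 | step 10 | 5-[2,5-bis(benzyloxy)-3,4-dimethoxyphenyl]-3-[4-methoxy-2,6-bis(methoxymethoxy)phenyl]-4,5-dihydroisoxazole (racemic) | COCOc1cc(OC)cc(OCOC)c1C1=NOC(c2cc(OCc3ccccc3)c(OC)c(OC)c2OCc2ccccc2)C1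
F3 | step 9 | 3-[2,5-bis(benzyloxy)-3,4-dimethoxyphenyl]-1-[4-methoxy-2,6-bis(methoxymethoxy)phenyl]prop-2-yn-1-ol (racemic) | COCOc1cc(OC)cc(OCOC)c1C(O)C#Cc1cc(OCc2ccccc2)c(OC)c(OC)c1OCc1ccccc1
F4 | step 9 | 3-[2,5-bis(benzyloxy)-3,4-dimethoxyphenyl]-1-[4-methoxy-2,6-bis(methoxymethoxy)phenyl]prop-2-yn-1-one | COCOc1cc(OC)cc(OCOC)c1C(=O)C#Cc1cc(OCc2ccccc2)c(OC)c(OC)c1OCc1ccccc1
F5 | step 9 | (E)-3-[2,5-bis(benzyloxy)-3,4-dimethoxyphenyl]-3-(diethylamino)-1-[4-methoxy-2,6-bis(methoxymethoxy)phenyl]prop-2-en-1-one | CCN(CC)/C(=C/C(=O)c1c(OCOC)cc(OC)cc1OCOC)c1cc(OCc2ccccc2)c(OC)c(OC)c1OCc1ccccc1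
F6 | step 4 | 1,4-bis(benzyloxy)-5-bromo-2,3-dimethoxybenzene | COc1c(OC)c(OCc2ccccc2)c(Br)cc1OCc1ccccc1
F0 | step 13 | none | none
A1 | alternative 1 | 4-(3,3-diethoxyprop-1-en-2-yl)-4-hydroxy-2,3-dimethoxycyclobut-2-en-1-one (racemic) | CCOC(OCC)C(=C)C1(O)C(OC)=C(OC)C1=O
A2 | alternative 1 | 2-(diethoxymethyl)-5,6-dimethoxybenzene-1,4-diol | CCOC(OCC)c1cc(O)c(OC)c(OC)c1O
A3 | alternative 2 | 1-[2,5-bis(benzyloxy)-3,4-dimethoxyphenyl]-4-(4-methoxy-2-oxo-2H-pyran-6-yl)butane-1,3-dione | COc1cc(CC(=O)CC(=O)c2cc(OCc3ccccc3)c(OC)c(OC)c2OCc2ccccc2)oc(=O)c1
A4 | alternative 2 | 1-[2,5-bis(benzyloxy)-3,4-dimethoxyphenyl]-3-(2,6-dihydroxy-4-methoxyphenyl)propane-1,3-dione | COc1cc(O)c(C(=O)CC(=O)c2cc(OCc3ccccc3)c(OC)c(OC)c2OCc2ccccc2)c(O)c1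
A5 | alternative 3 | 5-(benzyloxy)-2-ethynyl-7-methoxy-4H-chromen-4-one | C#Cc1cc(=O)c2c(OCc3ccccc3)cc(OC)cc2o1
A6 | alternative 3 | tert-butyl[(3,4-dimethoxyfuran-2-yl)oxy]dimethylsilane | COc1coc(O[Si](C)(C)C(C)(C)C)c1OC
A7 | alternative 3 | 5-(benzyloxy)-2-{2-[(tert-butyldimethylsilyl)oxy]-5-hydroxy-3,4-dimethoxyphenyl}-7-methoxy-4H-chromen-4-one | COc1cc(OCc2ccccc2)c2c(=O)cc(-c3cc(O)c(OC)c(OC)c3O[Si](C)(C)C(C)(C)C)oc2c1
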